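The unit I count in is the working minute: turnovers made so far, divided by the turnovers per minute (the turnover frequency) at the early rate, which I read as a run's second reading over its time. The bench you take over carries the south-west flask, with 870 mM starting material on 1.20 mM free catalyst.

| setting | north | west | south | east | south-west |
|---|---|---|---|---|---|
| starting material | 120 mM | 72.0 mM | 360 mM | 120 mM | 870 mM |
| free catalyst | 1.20 mM | 1.20 mM | 1.20 mM | 0.600 mM | 1.20 mM |
| time |  |  |  |  | 32 min |

- north run (time / min: [target] / mM): 1.3: 9.0; 2.2: 15.4; 3.7: 24.1; 6.4: 37.1; 11: 52.8; 19: 67.9; 32: 77.6
- west run (time / min: [target] / mM): 1.3: 7.4; 2.2: 11.9; 3.7: 16.1; 6.4: 25.5; 11: 34.0; 19: 42.0; 32: 46.7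
- south run (time / min: [target] / mM): 1.3: 12.8; 2.2: 21.4; 3.7: 35.4; 6.4: 59.9; 11: 97.9; 19: 150.8; 32: 207.0
- east run (time / min: [target] / mM): 1.3: 4.9; 2.2: 7.5; 3.7: 12.4; 6.4: 20.7; 11: 30.8; 19: 46.6; 32: 60.8

(readings scatter by 0.6 mM)

- the power of [starting material] that the first rate follows, about the charge of the north run; measure it at two percent of starting material made into target (one fixed amount of target, the same in the runs compared)
- the power of [free catalyst] that the first rate follows, about the charge of the north run; measure it at two percent of starting material made into target
- target in the south-west run at 32 min, as a share of the starting material charged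

- Overall: starting material -> target, with free catalyst as catalyst.
- Constant volume, constant temperature.
- What is held in complexes is read along with the free species.
- An order is taken over about fifteen percent of the charge, up and down.

The south run reads an early rate of 9.73 mM min⁻¹, so at 32 min it shows 21.3 min of c(target) over early rate, the working minutes, and has lost 10.7 min of the clock. The west run, with an early rate of 5.41 mM min⁻¹, shows 8.63 min.

I pass a bending curve through the early rates of the west and south runs and carry it to the south-west charge:

half-rate charge = 89.8 mM
top rate = 12.2 mM min⁻¹
south-west early rate = 11.0 mM min⁻¹

The south run's early rate stands 20.0% below the top and the south-west's 9.35%. My own assumption, taken from the nearest charge, is that lost minutes shrink in that proportion: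

lost = 5.02 min
working minutes = 27.0 min
c(target) = 297 mM, a share of 34.2%

That is my estimate for the south-west flask at 32 min. Do not change the free catalyst: the east run, at 0.600 mM, had half the north run's early rate and showed 17.8 min of working time against the north run's 11.1 min, so I hold this count to 1.20 mM.

The forecast gives 0.43, 0.98 and 35%, against my 34.2% for the last, noting that “the east curve overlays the north curve on catalyst×time”.

The flask gives 0.46, 1.0 and 35.4%, from these equations:

    free catalyst + starting material ⇌ catalyst-substrate complex, settled at all times (11.50 M⁻¹)
    catalyst-substrate complex ⇌ target + free catalyst (10.50 min⁻¹, 8.160 M⁻¹ min⁻¹)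
    2 free catalyst → 2 spent catalyst (94.80 M⁻¹ min⁻¹)
    target → decomposed product (0.005688 min⁻¹)

Over all runs the best power-law order in starting material is 0.74, higher than the 0.46 of the first rate. By 32 min the south-west flask has made 308 mM target, or 257 turnovers per free catalyst charged. At its early rate that is 28.0 min of working time, more than the 21.3 min of the south run, and 4.00 min short of the clock.

The data stem from a simulated flask on assumed constants; noise was put on by code.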